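**Plan**

1. Numbering used throughout: ring A is the cyclopentane C1–C5 (C4 quaternary, C1 and C5 shared with the seven-membered ring C5=C6, C7, C8, C9, C10, C1). C11 is the carbinol carbon on C7, C10 bears a methyl group, and C9' is the benzylic CH.
2. Retrosynthesis: add three O-methyl groups and a C8=C9 double bond. The resulting cyclohepta-1,4-diene carries the array C10–C1–C5=C6–C7–C8=C9, the product pattern of a Cope rearrangement of a cis-divinylcyclopropane (ring C6–C7–C8). C1–C10 is therefore cut by retro-[3,3] and C5–C6 by retro-coupling, giving alkenyl triflate 8 and the all-cis iodocyclopropane 15.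
3. Fragment A: a dihydrocoumarin serves as a temporary ring. Cu-catalysed conjugate addition sets C9', and two lactone-enolate alkylations build quaternary C4 trans to the isobutyl group. SmI2 acyl substitution then closes ring A and releases the phenol; methylation, triflation and double formylation give 8.
4. Fragment B: a (Z)-iodoalkenyl diazoacetate is cyclised by enantioselective intramolecular cyclopropanation; the lactone tether fixes the all-cis cyclopropane and the absolute configuration at C7. Lactol formation and E-olefination give 15.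
5. Negishi coupling and Cope rearrangement in one pot join the fragments and close the seven-membered ring; the boat transition state sets C1 and C10 relative to C7. Diimide reduction of C8=C9 and thiolate demethylation finish the synthesis.

Key step: step 14

Remark: the enantiomers of the ferrocenyl diphosphine (step 1) and of the dirhodium carboxamidate (step 11) are those that give the configurations drawn. Rh2(5S-MEPY)4 is assigned by analogy with its behaviour toward (Z)-allylic diazoacetates, and the mirror-image catalyst is used if the sense proves opposite.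

**Route**

Step 1
Reactants: 1 5,7-dimethoxycoumarin
Product: 2 (4R)-5,7-dimethoxy-4-(2-methylpropyl)chroman-2-one
Conditions: i-BuMgBr (1.5 equiv), CuBr·SMe2 (5 mol %), Josiphos-type ferrocenyl diphosphine (6 mol %), CH2Cl2, −72 °C; aq NH4Cl
Reagents that add atoms: isobutylmagnesium bromide, CC(C)C[Mg]Br
Why: Copper-catalysed asymmetric conjugate addition of a Grignard reagent to the coumarin enoate; the chiral diphosphine–copper complex delivers isobutyl to one face of C4 and so sets the benzylic centre C9' (R in 2).

Step 2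
Reactants: 2 (4R)-5,7-dimethoxy-4-(2-methylpropyl)chroman-2-one
Product: 3 trans-5,7-dimethoxy-3-methyl-4-(2-methylpropyl)chroman-2-one
Conditions: LiN(SiMe3)2, THF, −78 °C; MeI
Reagents that add atoms: iodomethane, CI
Why: Lactone enolate alkylation; methyl should enter anti to the isobutyl group (trans product), but this centre is planarised again in step 3, so its configuration is immaterial.

Step 3
Reactants: 3 trans-5,7-dimethoxy-3-methyl-4-(2-methylpropyl)chroman-2-one
Product: 4 3-(3-iodopropyl)-5,7-dimethoxy-3-methyl-4-(2-methylpropyl)chroman-2-one (methyl cis and iodopropyl trans to isobutyl)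
Conditions: LiN(i-Pr)2, THF–DMPU, −78 °C; I(CH2)3I (4 equiv), −78 → −20 °C
Reagents that add atoms: 1,3-diiodopropane, ICCCI
Why: Second enolate alkylation (quaternisation): the peri methoxy group holds the isobutyl group pseudoaxial, so the iodide enters the enolate face trans to it; this leaves methyl cis to isobutyl and sets quaternary C4 in the configuration of the target relative to C9', while the excess of diiodide suppresses double alkylation.

Step 4
Reactants: 4 3-(3-iodopropyl)-5,7-dimethoxy-3-methyl-4-(2-methylpropyl)chroman-2-one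
Product: 5 2-[1-(2-hydroxy-4,6-dimethoxyphenyl)-3-methylbutyl]-2-methylcyclopentan-1-one (C4 and C9' as in the target)
Conditions: SmI2 (2.5 equiv), Fe(dbm)3 [tris(dibenzoylmethanato)iron] (2 mol %), THF, −30 → 0 °C; aq NH4Cl
Reagents that add atoms: none
Why: SmI2-mediated intramolecular nucleophilic acyl substitution (Barbier type): the primary alkylsamarium adds 5-exo to the aryl ester carbonyl and the tetrahedral intermediate expels the phenoxide, so ring A closes as a 2,2-disubstituted cyclopentanone while the temporary lactone ring opens, without touching either stereocentre.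

Step 5
Reactants: 5 2-[1-(2-hydroxy-4,6-dimethoxyphenyl)-3-methylbutyl]-2-methylcyclopentan-1-one
Product: 6 2-methyl-2-[3-methyl-1-(2,4,6-trimethoxyphenyl)butyl]cyclopentan-1-one
Conditions: MeI, K2CO3, acetone, 50 °C
Reagents that add atoms: iodomethane, CI
Why: Williamson O-methylation of the phenol (K2CO3 does not enolise the hindered ketone), any ring-chain hemiketal tautomer draining through the phenoxide.

Step 6
Reactants: 6 2-methyl-2-[3-methyl-1-(2,4,6-trimethoxyphenyl)butyl]cyclopentan-1-one
Product: 7 5-methyl-5-[3-methyl-1-(2,4,6-trimethoxyphenyl)butyl]cyclopent-1-en-1-yl trifluoromethanesulfonate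
Conditions: KN(SiMe3)2, THF, −78 °C; PhNTf2
Reagents that add atoms: N-phenylbis(trifluoromethanesulfonimide), O=S(=O)(N(c1ccccc1)S(=O)(=O)C(F)(F)F)C(F)(F)F
Why: Enol triflate formation from the potassium enolate; C4 is quaternary, so deprotonation is possible only at C1 and the C1=C5 alkenyl triflate forms regiospecifically.

Step 7
Reactants: 7 5-methyl-5-[3-methyl-1-(2,4,6-trimethoxyphenyl)butyl]cyclopent-1-en-1-yl trifluoromethanesulfonate
Product: 8 5-[1-(3,5-diformyl-2,4,6-trimethoxyphenyl)-3-methylbutyl]-5-methylcyclopent-1-en-1-yl trifluoromethanesulfonate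
Conditions: Cl2CHOMe (6 equiv), TiCl4 (6 equiv), CH2Cl2, −78 → 0 °C; H2O
Reagents that add atoms: dichloromethyl methyl ether, COC(Cl)Cl
Why: Rieche formylation (electrophilic aromatic substitution by the methoxychlorocarbenium ion) at the two ring positions that each lie between two methoxy groups; the electron-poor alkenyl triflate is inert to the electrophile and no stereocentre is involved.

Step 8
Reactants: 9 ethyl (Z)-3-iodoacrylate
Product: 10 (Z)-4-iodo-2-methylbut-3-en-2-ol
Conditions: MeMgBr (3 equiv), Et2O, −78 → 0 °C; aq NH4Cl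
Reagents that add atoms: methylmagnesium bromide, C[Mg]Br
Why: Double Grignard addition to the ester; at low temperature carbonyl addition outruns attack at the iodine-bearing carbon and the Z alkene geometry is retained.

Step 9
Reactants: 10 (Z)-4-iodo-2-methylbut-3-en-2-ol
Product: 11 (Z)-4-iodo-2-methylbut-3-en-2-yl bromoacetate
Conditions: BrCH2COBr, pyridine, CH2Cl2, 0 °C
Reagents that add atoms: bromoacetyl bromide, BrCC(Br)=O
Why: O-acylation of the tertiary alcohol with the reactive acyl bromide under pyridine catalysis.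

Step 10
Reactants: 11 (Z)-4-iodo-2-methylbut-3-en-2-yl bromoacetate
Product: 12 (Z)-4-iodo-2-methylbut-3-en-2-yl diazoacetate
Conditions: TsNHNHTs, DBU, THF, 0 °C
Reagents that add atoms: N,N'-bis(p-toluenesulfonyl)hydrazine, Cc1ccc(cc1)S(=O)(=O)NNS(=O)(=O)c1ccc(C)cc1
Why: Diazoacetate synthesis by the ditosylhydrazine method: SN2 displacement of bromide by the sulfonyl hydrazide and base-induced loss of two sulfinate ions.

Step 11
Reactants: 12 (Z)-4-iodo-2-methylbut-3-en-2-yl diazoacetate
Product: 13 (1R,5S,6R)-6-iodo-4,4-dimethyl-3-oxabicyclo[3.1.0]hexan-2-one (iodine endo, all-cis cyclopropane)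
Conditions: Rh2(5S-MEPY)4 {dirhodium tetrakis[methyl (5S)-2-oxopyrrolidine-5-carboxylate]} (1 mol %), CH2Cl2, 40 °C, slow addition
Reagents that add atoms: none
Why: Enantioselective intramolecular cyclopropanation of an allylic diazoacetate by a chiral dirhodium carboxamidate carbene: addition to the Z alkene is stereospecific (iodine stays cis to the carbinol carbon), the lactone tether forces the carbonyl carbon cis as well, giving the all-cis cyclopropane, and the catalyst selects the alkene face and thus the absolute configuration of C6, C7 and C8.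

Step 12
Reactants: 13 (1R,5S,6R)-6-iodo-4,4-dimethyl-3-oxabicyclo[3.1.0]hexan-2-one
Product: 14 6-iodo-4,4-dimethyl-3-oxabicyclo[3.1.0]hexan-2-ol (lactol, anomers)
Conditions: i-Bu2AlH (1.1 equiv), CH2Cl2, −78 °C; aq potassium sodium tartrate
Reagents that add atoms: none
Why: Partial reduction of the lactone to the lactol with i-Bu2AlH at low temperature, the aluminium hemiacetal surviving until work-up; the cyclopropyl iodide is inert.

Step 13
Reactants: 14 6-iodo-4,4-dimethyl-3-oxabicyclo[3.1.0]hexan-2-ol
Product: 15 2-[(1S,2S,3S)-2-iodo-3-[(E)-prop-1-enyl]cyclopropyl]propan-2-ol (all-cis)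
Conditions: CrCl2 (8 equiv), CH3CHI2 (2 equiv), THF, 25 °C
Reagents that add atoms: 1,1-diiodoethane, CC(I)I
Why: Takai–Utimoto ethylidenation of the hydroxy aldehyde in equilibrium with the lactol: the geminal dichromium reagent gives the E alkene selectively and tolerates the free tertiary alcohol and the cyclopropyl iodide.

Step 14
Reactants: 15 2-[(1S,2S,3S)-2-iodo-3-[(E)-prop-1-enyl]cyclopropyl]propan-2-ol; 8 5-[1-(3,5-diformyl-2,4,6-trimethoxyphenyl)-3-methylbutyl]-5-methylcyclopent-1-en-1-yl trifluoromethanesulfonate
Product: 18 tri-O-methyl 8,9-didehydro precursor of the target (bicyclic cyclohepta-1,4-diene with H1 and H10 and the hydroxyisopropyl group all cis), via cyclopropylzinc chloride 16 (not isolated), via cis-divinylcyclopropane 17 (not isolated)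
Conditions: 15 (1.3 equiv), t-BuLi (3 equiv per 15), Et2O, −78 °C; ZnCl2, THF, −78 → 23 °C; 8, Pd(OAc)2 (5 mol %), SPhos (10 mol %), THF, 60 °C; then PhMe, 110 °C
Reagents that add atoms: none
Why: Iodine–lithium exchange and transmetalation give the configurationally stable cyclopropylzinc 16, whose Negishi coupling with alkenyl triflate 8 (oxidative addition, transmetalation, reductive elimination with retention at C6) makes the C5–C6 bond; the resulting cis-1,2-dialkenylcyclopropane 17 then undergoes the divinylcyclopropane–cycloheptadiene (Cope) rearrangement on heating, the closest known reaction type being seven-ring annulation by coupling of a 2-vinylcyclopropyl metal to a functionalised cycloalkene followed by Cope rearrangement. The seven-membered ring closes by a concerted [3,3] shift through the boat transition state with both alkenyl groups folded over the three-membered ring: the C6–C8 bond breaks, the C1–C10 bond forms, and the C5=C6 and C8=C9 double bonds appear. C1 and C10 are set by the boat geometry: the E-propenyl group and the ring alkene both turn their hydrogen atoms inward, so H1 and H10 end cis to each other and cis to the syn substituent on C7, which is the hydroxyisopropyl group because 15 is all-cis; C7 is carried unchanged from 15. The face of C1 that is used lies on the methyl side of quaternary C4, away from the aryl(isobutyl)methyl group, so the two enantiopure fragments are a matched pair. The step needs the rearrangement to outrun cyclopropane stereomutation; the absence of any Z substituent on either alkene terminus secures this, although the syn carbinol raises the barrier and makes heating to 110 °C necessary.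

Step 15
Reactants: 18 tri-O-methyl 8,9-didehydro precursor of the target
Product: 19 tri-O-methyl ether of the target
Conditions: KO2CN=NCO2K (excess), AcOH, MeOH–CH2Cl2, 0 → 23 °C
Reagents that add atoms: none
Why: Diimide reduction (concerted syn transfer of H2): the unhindered cis-disubstituted C8=C9 bond reacts while the trisubstituted C5=C6 bond next to quaternary C4 and the aldehydes do not, and no stereocentre is affected.

Step 16
Reactants: 19 tri-O-methyl ether of the target
Product: 20 target CNP0281883.1
Conditions: NaSEt (12 equiv), DMF, 100 °C; aq NaH2PO4 (pH 4–5), 0 °C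
Reagents that add atoms: none
Why: Nucleophilic O-demethylation (SN2 at methyl) by ethanethiolate: each methoxy group is ortho or para to a formyl group, so the aryloxide is a good leaving group, and the basic, non-acidic medium spares the tertiary alcohol, the C5=C6 alkene and all stereocentres.

**Compound list**

1 | 5,7-dimethoxycoumarin | O=c1ccc2c(OC)cc(OC)cc2o1 | starting material
2 | (4R)-5,7-dimethoxy-4-(2-methylpropyl)chroman-2-one | CC(C)C[C@@H]1CC(=O)Oc2cc(OC)cc(OC)c12 | intermediate
3 | trans-5,7-dimethoxy-3-methyl-4-(2-methylpropyl)chroman-2-one | CC(C)C[C@@H]1[C@@H](C)C(=O)Oc2cc(OC)cc(OC)c12 | intermediate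
4 | 3-(3-iodopropyl)-5,7-dimethoxy-3-methyl-4-(2-methylpropyl)chroman-2-one (methyl cis to isobutyl) | CC(C)C[C@@H]1[C@@](C)(CCCI)C(=O)Oc2cc(OC)cc(OC)c12 | intermediate
5 | 2-[1-(2-hydroxy-4,6-dimethoxyphenyl)-3-methylbutyl]-2-methylcyclopentan-1-one (C4, C9' as in target) | CC(C)C[C@@H](c1c(O)cc(OC)cc1OC)[C@@]1(C)CCCC1=O | intermediate
6 | 2-methyl-2-[3-methyl-1-(2,4,6-trimethoxyphenyl)butyl]cyclopentan-1-one | CC(C)C[C@@H](c1c(OC)cc(OC)cc1OC)[C@@]1(C)CCCC1=O | intermediate
7 | 5-methyl-5-[3-methyl-1-(2,4,6-trimethoxyphenyl)butyl]cyclopent-1-en-1-yl triflate | CC(C)C[C@@H](c1c(OC)cc(OC)cc1OC)[C@@]1(C)CCC=C1OS(=O)(=O)C(F)(F)F | intermediate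
8 | 5-[1-(3,5-diformyl-2,4,6-trimethoxyphenyl)-3-methylbutyl]-5-methylcyclopent-1-en-1-yl triflate | CC(C)C[C@@H](c1c(OC)c(C=O)c(OC)c(C=O)c1OC)[C@@]1(C)CCC=C1OS(=O)(=O)C(F)(F)F | intermediate
9 | ethyl (Z)-3-iodoacrylate | CCOC(=O)/C=C\I | starting material
10 | (Z)-4-iodo-2-methylbut-3-en-2-ol | CC(C)(O)/C=C\I | intermediate
11 | (Z)-4-iodo-2-methylbut-3-en-2-yl bromoacetate | CC(C)(OC(=O)CBr)/C=C\I | intermediate
12 | (Z)-4-iodo-2-methylbut-3-en-2-yl diazoacetate | CC(C)(OC(=O)C=[N+]=[N-])/C=C\I | intermediate
13 | (1R,5S,6R)-6-iodo-4,4-dimethyl-3-oxabicyclo[3.1.0]hexan-2-one | CC1(C)OC(=O)[C@@H]2[C@H](I)[C@H]12 | intermediate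
14 | 6-iodo-4,4-dimethyl-3-oxabicyclo[3.1.0]hexan-2-ol (lactol, anomeric centre as formed) | CC1(C)OC(O)[C@@H]2[C@H](I)[C@H]12 | intermediate
15 | 2-[(1S,2S,3S)-2-iodo-3-[(E)-prop-1-enyl]cyclopropyl]propan-2-ol (all-cis) | C/C=C/[C@@H]1[C@H](I)[C@@H]1C(C)(C)O | intermediate
16 | all-cis cyclopropylzinc chloride from 15 (lithium alkoxide) | C/C=C/[C@@H]1[C@H]([Zn]Cl)[C@@H]1C(C)(C)O[Li] | intermediate (not isolated)
17 | cis-divinylcyclopropane: 8 with the triflate replaced by the all-cis 2-(2-hydroxypropan-2-yl)-3-[(E)-prop-1-enyl]cyclopropyl group | CC(C)C[C@@H](c1c(OC)c(C=O)c(OC)c(C=O)c1OC)[C@@]1(C)CCC=C1[C@H]2[C@@H](/C=C/C)[C@H]2C(C)(C)O | intermediate (not isolated)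
18 | tri-O-methyl 8,9-didehydro precursor (cyclohepta-1,4-diene; H1, H10, hydroxyisopropyl all cis) | CC(C)C[C@@H](c1c(OC)c(C=O)c(OC)c(C=O)c1OC)[C@@]1(C)CC[C@H]2C1=C[C@H](C(C)(C)O)C=C[C@H]2C | intermediate
19 | tri-O-methyl ether of the target | CC(C)C[C@@H](c1c(OC)c(C=O)c(OC)c(C=O)c1OC)[C@@]1(C)CC[C@H]2C1=C[C@H](C(C)(C)O)CC[C@H]2C | intermediate
20 | CNP0281883.1 | CC(C)C[C@@H](c1c(O)c(C=O)c(O)c(C=O)c1O)[C@@]1(C)CC[C@H]2C1=C[C@H](C(C)(C)O)CC[C@H]2C | target

**Count and risks**

Total steps: 16. Longest linear sequence: 10 (steps 1–7, then 14–16); the second branch is steps 8–13.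

Steps most likely to fail:

1. Step 14. The hydroxyisopropyl group on C7 must sit on the concave side of the boat. If this raises the [3,3] barrier toward that for homolysis of the doubly allylic C6–C8 bond, the cyclopropane stereomutates before it rearranges and the C7/C1/C10 relationship is scrambled; slow coupling at the crowded alkenyl triflate would add to the loss. The fallback carries a flat syn substituent through the rearrangement and builds the carbinol afterwards; it sets out from 9 and 8 and returns at 19. Reduction of 9 with i-Bu2AlH gives (Z)-3-iodoprop-2-en-1-ol F1, which is converted as in steps 9 and 10 into its bromoacetate F2 and diazoacetate F3. Cyclisation with the mirror-image catalyst Rh2(5R-MEPY)4 should give the all-cis 6-iodo-3-oxabicyclo[3.1.0]hexan-2-one F4, in which the lactone carbonyl is now the future C11. Opening with Me(MeO)NH·HCl and AlMe3 gives the hydroxy Weinreb amide F5, Dess–Martin oxidation the aldehyde F6, and ethylidenation (CrCl2, CH3CHI2) the (E)-propenyl iodocyclopropane amide F7. Triflate 8 is protected as its bis(dimethyl acetal) F8 (HC(OMe)3, MeOH, PPTS). Iodine–magnesium exchange of F7 (i-PrMgCl·LiCl, −40 °C), ZnCl2 and Negishi coupling with F8 give the cis-divinylcyclopropane F9 (not isolated), whose syn group is a planar amide, and Cope rearrangement gives the diene amide F10. Diimide reduction gives the cycloheptene amide F11, MeLi at −78 °C the methyl ketone F12, and MeMgBr with CeCl3 the carbinol bis-acetal F13. Mild acetal hydrolysis (PPTS, aqueous acetone) then gives 19.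

2. Step 11. The carboxamidate carbene may discriminate poorly between the alkene faces with a tertiary ester and an electron-poor iodoalkene, or be diverted into C–H insertion at the geminal methyl groups. The fallback replaces asymmetric catalysis by resolution; it sets out from 12 and returns at 14. Cyclisation of 12 with achiral Rh2(OAc)4 gives the racemic lactone F14, and i-Bu2AlH reduction gives the racemic lactol F15. Acetalisation with (−)-menthol (PPTS, CH2Cl2) gives diastereomeric menthyl acetals that are separated; the one with the required cyclopropane configuration, menthyl acetal F16, is hydrolysed (aq AcOH, THF) to 14.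

3. Step 1. The peri methoxy group shields C4 and the electron-rich lactone is a weak acceptor, so conversion may be low, 1,2-addition may compete, or enantioface selection may be poor. The fallback installs the isobutyl group first and sets C9' by hydride delivery; it bypasses 1 (commercial 3,5-dimethoxyphenol is used in its place) and returns at 2. Pechmann condensation of 3,5-dimethoxyphenol with ethyl 5-methyl-3-oxohexanoate (H2SO4) gives 4-isobutyl-5,7-dimethoxycoumarin F17. Asymmetric copper hydride conjugate reduction (Cu(OAc)2, DTBM-SEGPHOS, (EtO)2MeSiH, t-BuOH, PhMe) then gives 2.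

**Further compounds**

F1 | step 14 | (Z)-3-iodoprop-2-en-1-ol | OC/C=C\I
F2 | step 14 | (Z)-3-iodoprop-2-enyl bromoacetate | BrCC(=O)OC/C=C\I
F3 | step 14 | (Z)-3-iodoprop-2-enyl diazoacetate | [N-]=[N+]=CC(=O)OC/C=C\I
F4 | step 14 | all-cis 6-iodo-3-oxabicyclo[3.1.0]hexan-2-one (iodine endo) | O=C1OC[C@@H]2[C@H](I)[C@H]12
F5 | step 14 | all-cis 2-(hydroxymethyl)-3-iodo-N-methoxy-N-methylcyclopropane-1-carboxamide | CON(C)C(=O)[C@H]1[C@@H](I)[C@H]1CO
F6 | step 14 | all-cis 2-formyl-3-iodo-N-methoxy-N-methylcyclopropane-1-carboxamide | CON(C)C(=O)[C@H]1[C@@H](I)[C@H]1C=O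
F7 | step 14 | all-cis 2-iodo-N-methoxy-N-methyl-3-[(E)-prop-1-enyl]cyclopropane-1-carboxamide | CON(C)C(=O)[C@H]1[C@@H](I)[C@H]1/C=C/C
F8 | step 14 | bis(dimethyl acetal) of 8 | CC(C)C[C@@H](c1c(OC)c(C(OC)OC)c(OC)c(C(OC)OC)c1OC)[C@@]1(C)CCC=C1OS(=O)(=O)C(F)(F)F
F9 | step 14 | cis-divinylcyclopropane Weinreb amide (bis-acetal, not isolated) | CC(C)C[C@@H](c1c(OC)c(C(OC)OC)c(OC)c(C(OC)OC)c1OC)[C@@]1(C)CCC=C1[C@H]2[C@@H](/C=C/C)[C@H]2C(=O)N(C)OC
F10 | step 14 | cyclohepta-1,4-diene Weinreb amide (bis-acetal) | CC(C)C[C@@H](c1c(OC)c(C(OC)OC)c(OC)c(C(OC)OC)c1OC)[C@@]1(C)CC[C@H]2C1=C[C@H](C(=O)N(C)OC)C=C[C@H]2C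
F11 | step 14 | cycloheptene Weinreb amide (bis-acetal) | CC(C)C[C@@H](c1c(OC)c(C(OC)OC)c(OC)c(C(OC)OC)c1OC)[C@@]1(C)CC[C@H]2C1=C[C@H](C(=O)N(C)OC)CC[C@H]2C
F12 | step 14 | C7 methyl ketone (bis-acetal) | CC(C)C[C@@H](c1c(OC)c(C(OC)OC)c(OC)c(C(OC)OC)c1OC)[C@@]1(C)CC[C@H]2C1=C[C@H](C(C)=O)CC[C@H]2C
F13 | step 14 | bis(dimethyl acetal) of 19 | CC(C)C[C@@H](c1c(OC)c(C(OC)OC)c(OC)c(C(OC)OC)c1OC)[C@@]1(C)CC[C@H]2C1=C[C@H](C(C)(C)O)CC[C@H]2C
F14 | step 11 | racemic 6-endo-iodo-4,4-dimethyl-3-oxabicyclo[3.1.0]hexan-2-one (both enantiomers) | CC1(C)OC(=O)[C@@H]2[C@H](I)[C@H]12.CC1(C)OC(=O)[C@H]2[C@@H](I)[C@@H]12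
F15 | step 11 | racemic lactol (both enantiomers) | CC1(C)OC(O)[C@@H]2[C@H](I)[C@H]12.CC1(C)OC(O)[C@H]2[C@@H](I)[C@@H]12
F16 | step 11 | (−)-menthyl acetal of lactol 14 (anomeric centre as formed) | CC(C)[C@@H]1CC[C@@H](C)C[C@H]1OC1OC(C)(C)[C@H]2[C@@H](I)[C@@H]12
F17 | step 1 | 4-isobutyl-5,7-dimethoxycoumarin | CC(C)Cc1cc(=O)oc2cc(OC)cc(OC)c12
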